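**Strategy.** The quinone ring is numbered C1 (C=O), C2 (OH), C3 (icosyl), C4 (C=O), C5 (OMe), C6 (H). The four-carbon unit C1–C6–C5–C4, with its oxygens on C1, C4 and C5, is the silyl dienol ether of methyl tetronate (a 4-methoxy-2-silyloxyfuran ring). C2–C3 is an acetyl-activated alkyne, tetracos-3-yn-2-one, whose acetyl group is a latent C2 hydroxyl. One thermal [4+2] cycloaddition forms C1–C2 and C3–C4; the oxygen bridge then opens and the six-membered carbocycle emerges as a pentasubstituted hydroquinone monosilyl ether. Baeyer–Villiger oxidation, deprotection and aerobic oxidation finish the quinone.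

Key step: step 4

Remark: the target is achiral and is drawn as its 2-hydroxy-1,4-dione tautomer; the only stereocentres on the route are the two bridgehead carbons of the transient cycloadduct 9, which is racemic and loses both on aromatisation.

**Step 1**
Reactants: 1 4-methoxyfuran-2(5H)-one (methyl tetronate)
Product: 2 tert-butyl[(4-methoxyfuran-2-yl)oxy]dimethylsilane
Conditions: TBSOTf, Et3N, CH2Cl2, 0 °C to rt
Reagents that add atoms: tert-butyldimethylsilyl trifluoromethanesulfonate, CC(C)(C)[Si](C)(C)OS(=O)(=O)C(F)(F)F
Why: Soft enolisation of a butenolide (silyl dienol ether formation), in which O-silylation of the lactone carbonyl acidifies C5–H and triethylamine removes it to give the aromatic 2-silyloxyfuran.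

**Step 2**
Reactants: 3 ethynyltrimethylsilane; 4 1-bromoicosane
Product: 6 (docos-1-yn-1-yl)trimethylsilane, via lithium (trimethylsilyl)acetylide 5 (not isolated)
Conditions: n-BuLi, THF, −78 °C; then 4, DMPU, −78 °C to rt
Reagents that add atoms: none
Why: SN2 alkylation of a lithium acetylide with an unhindered primary bromide, accelerated by the dipolar cosolvent, the silyl group blocking the second alkyne terminus.

**Step 3**
Reactants: 6 (docos-1-yn-1-yl)trimethylsilane; 7 acetyl chloride
Product: 8 tetracos-3-yn-2-one
Conditions: AlCl3, CH2Cl2, 0 °C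
Reagents that add atoms: none
Why: Friedel–Crafts-type ipso acylation of an alkynylsilane, in which the acylium ion attacks the silicon-bearing carbon through a β-silyl-stabilised vinyl cation and chloride removes the silyl group to give the conjugated ynone.

**Step 4**
Reactants: 2 tert-butyl[(4-methoxyfuran-2-yl)oxy]dimethylsilane; 8 tetracos-3-yn-2-one
Product: 10 1-[6-(tert-butyldimethylsilyloxy)-3-hydroxy-2-icosyl-4-methoxyphenyl]ethanone, via oxanorbornadiene cycloadduct 9 (not isolated)
Conditions: PhMe, 90 °C, sealed tube, Ar (2 in slight excess)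
Reagents that add atoms: none
Why: The furan is a cyclic 1-silyloxy-3-methoxybutadiene whose HOMO is raised and largest at C5, while the acetyl group lowers the alkyne LUMO and makes the chain-bearing β-carbon the electrophilic end, so a polarised, asynchronous intermolecular Diels–Alder reaction joins furan C5 to the β-carbon and furan C2 to the α-carbon and closes the six-membered carbocycle by [4+2] annulation (cycloadduct 9). In 9 the bridge C–O bond at the silyloxy-bearing bridgehead ionises under the push of the silyloxy and vinylogous methoxy oxygens, and loss of the proton from the other bridgehead aromatises the ring, the former furan oxygen ending as the free phenol and the silyl group staying on the other para oxygen. The closest known reaction type is the cycloaddition of 2-silyloxyfurans with acetylenic esters and ketones followed by bridge opening to hydroquinone monoethers. No stereocentre is created in the product, since both bridgehead centres of racemic 9 are erased on aromatisation. The step needs regioselectivity only, and both donors (silyloxy on furan C2, methoxy on furan C4) direct the same terminus, C5, to the β-carbon, which places the icosyl group beside the new phenol carbon and the acetyl group beside the silyloxy carbon.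

**Step 5**
Reactants: 10 1-[6-(tert-butyldimethylsilyloxy)-3-hydroxy-2-icosyl-4-methoxyphenyl]ethanone
Product: 11 3-acetyl-4-[(tert-butyldimethylsilyl)oxy]-2-icosyl-6-methoxyphenyl acetate
Conditions: Ac2O, pyridine, DMAP (cat.), CH2Cl2, rt
Reagents that add atoms: acetic anhydride, CC(=O)OC(C)=O
Why: DMAP-catalysed acylation of a phenol, which shields the oxidation-prone hydroquinone oxygen from peracid with a group that is removed in the same final operation as the acetate made next.

**Step 6**
Reactants: 11 3-acetyl-4-[(tert-butyldimethylsilyl)oxy]-2-icosyl-6-methoxyphenyl acetate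
Product: 12 4-[(tert-butyldimethylsilyl)oxy]-2-icosyl-6-methoxy-1,3-phenylene diacetate
Conditions: mCPBA, TFA (cat.), CH2Cl2, 0 °C to rt
Reagents that add atoms: 3-chloroperoxybenzoic acid, OOC(=O)c1cccc(Cl)c1
Why: Baeyer–Villiger oxidation, in which the aryl group of the Criegee adduct, activated by its ortho silyloxy and para methoxy donors, migrates in preference to methyl and gives the aryl acetate, the aryl silyl ether and the existing acetate being inert to peracid.

**Step 7**
Reactants: 12 4-[(tert-butyldimethylsilyl)oxy]-2-icosyl-6-methoxy-1,3-phenylene diacetate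
Product: 14 Irisoquin-D (2-hydroxy-3-icosyl-5-methoxycyclohexa-2,5-diene-1,4-dione), via triol 13 (not isolated)
Conditions: K2CO3, MeOH, O2 (balloon), rt; then 1 M HCl
Reagents that add atoms: none
Why: Base-mediated transesterification of both aryl acetates and methanolysis of the aryl silyl ether release the hydroxyhydroquinone 13, whose anion is autoxidised by O2 to the only para-quinone that can form without C–O cleavage, and in methanol any addition–elimination at the methoxy-bearing carbon is degenerate.

**Compound list**
1 | 4-methoxyfuran-2(5H)-one (methyl tetronate) | COC1=CC(=O)OC1 | starting material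
2 | tert-butyl[(4-methoxyfuran-2-yl)oxy]dimethylsilane | COc1coc(O[Si](C)(C)C(C)(C)C)c1 | intermediate
3 | ethynyltrimethylsilane | C#C[Si](C)(C)C | starting material
4 | 1-bromoicosane | CCCCCCCCCCCCCCCCCCCCBr | starting material
5 | lithium (trimethylsilyl)acetylide | [Li]C#C[Si](C)(C)C | intermediate (not isolated)
6 | (docos-1-yn-1-yl)trimethylsilane | CCCCCCCCCCCCCCCCCCCCC#C[Si](C)(C)C | intermediate
7 | acetyl chloride | CC(=O)Cl | starting material
8 | tetracos-3-yn-2-one | CCCCCCCCCCCCCCCCCCCCC#CC(C)=O | intermediate
9 | 1-[1-(tert-butyldimethylsilyloxy)-3-icosyl-5-methoxy-7-oxabicyclo[2.2.1]hepta-2,5-dien-2-yl]ethanone (racemic) | CC(=O)C1=C(CCCCCCCCCCCCCCCCCCCC)C2OC1(O[Si](C)(C)C(C)(C)C)C=C2OC | intermediate (not isolated)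
10 | 1-[6-(tert-butyldimethylsilyloxy)-3-hydroxy-2-icosyl-4-methoxyphenyl]ethanone | CCCCCCCCCCCCCCCCCCCCc1c(O)c(OC)cc(O[Si](C)(C)C(C)(C)C)c1C(C)=O | intermediate
11 | 3-acetyl-4-[(tert-butyldimethylsilyl)oxy]-2-icosyl-6-methoxyphenyl acetate | CCCCCCCCCCCCCCCCCCCCc1c(OC(C)=O)c(OC)cc(O[Si](C)(C)C(C)(C)C)c1C(C)=O | intermediate
12 | 4-[(tert-butyldimethylsilyl)oxy]-2-icosyl-6-methoxy-1,3-phenylene diacetate | CCCCCCCCCCCCCCCCCCCCc1c(OC(C)=O)c(OC)cc(O[Si](C)(C)C(C)(C)C)c1OC(C)=O | intermediate
13 | 3-icosyl-5-methoxybenzene-1,2,4-triol | CCCCCCCCCCCCCCCCCCCCc1c(O)c(OC)cc(O)c1O | intermediate (not isolated)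
14 | Irisoquin-D, 2-hydroxy-3-icosyl-5-methoxycyclohexa-2,5-diene-1,4-dione | CCCCCCCCCCCCCCCCCCCCC1=C(O)C(=O)C=C(OC)C1=O | target

**Total step count:** 7
**Longest linear sequence:** 6 steps (steps 2, 3, 4, 5, 6, 7)

**Steps most likely to fail**

**Step 4.** The β-alkyl ynone may react so slowly that the silyloxyfuran desilylates or oligomerises first. Alternatively, the first C–C bond may form without ring closure, a Mukaiyama–Michael-type addition ending in silyl transfer. Silyl migration between the two para oxygens during bridge opening would be harmless, because steps 5 to 7 converge on the same triol.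

The fallback gives up the cycloaddition and builds the quinone on a preformed arene. It sets out from 4. Commercial 1,2,4,5-tetramethoxybenzene is lithiated with n-BuLi in THF (0 °C to rt) to (2,3,5,6-tetramethoxyphenyl)lithium F1, which is alkylated with 4 to 3-icosyl-1,2,4,5-tetramethoxybenzene F2. Oxidative demethylation with (NH4)2Ce(NO3)6 (tetravalent cerium) in MeCN/H2O should give 3-icosyl-2,5-dimethoxycyclohexa-2,5-diene-1,4-dione F3. Aqueous HClO4 in THF is then expected to hydrolyse preferentially the methoxy group flanked by the chain, which is twisted out of conjugation and so the more reactive vinylogous ester. The fallback comes back to the route at 14.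

**Step 6.** Peracid addition to the twisted, doubly ortho-substituted carbonyl may be slow, so that ring oxidation or acid-induced loss of the silyl ether competes.

The fallback carries a formyl group in place of acetyl through the same cycloaddition, so that oxygen insertion becomes a facile aldehyde oxidation. It sets out from 6. Protodesilylation (K2CO3, MeOH) gives docos-1-yne F4. Deprotonation with n-BuLi (THF, −78 °C) gives lithium docos-1-yn-1-ide F5, which is formylated with DMF and quenched inversely into aqueous KH2PO4 to give tricos-2-ynal F6. Heating F6 with furan 2 in toluene should give, by way of 1-(tert-butyldimethylsilyloxy)-3-icosyl-5-methoxy-7-oxabicyclo[2.2.1]hepta-2,5-diene-2-carbaldehyde F7, the phenol 6-[(tert-butyldimethylsilyl)oxy]-3-hydroxy-2-icosyl-4-methoxybenzaldehyde F8. Acetylation (Ac2O, pyridine, DMAP) gives 4-[(tert-butyldimethylsilyl)oxy]-3-formyl-2-icosyl-6-methoxyphenyl acetate F9. Dakin-type oxidation with mCPBA in CH2Cl2 gives 3-acetoxy-6-[(tert-butyldimethylsilyl)oxy]-2-icosyl-4-methoxyphenyl formate F10. Under the conditions of step 7, F10 is methanolysed to the triol, so the fallback comes back to the route at 13.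

**Step 7.** In the basic aerobic medium the hydrogen peroxide that forms may degrade the electron-rich quinone, cleavage of the silyl ether may lag behind oxidation, or the methoxy group may be lost if water intrudes.

The fallback separates deprotection from oxidation and runs both without base. It sets out from 12. Selective phenolic desilylation with KHF2 in MeOH at rt gives 4-hydroxy-2-icosyl-6-methoxy-1,3-phenylene diacetate F11. Acid methanolysis under argon (HCl generated from AcCl in MeOH, 50 °C) removes both acetates, and the fallback comes back to the route at 13. Triol 13 is then oxidised in the same flask with aqueous FeCl3 (trivalent iron) to 14.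

**Further compounds**
F1 | step 4 | (2,3,5,6-tetramethoxyphenyl)lithium | [Li]c1c(OC)c(OC)cc(OC)c1OC
F2 | step 4 | 3-icosyl-1,2,4,5-tetramethoxybenzene | CCCCCCCCCCCCCCCCCCCCc1c(OC)c(OC)cc(OC)c1OC
F3 | step 4 | 3-icosyl-2,5-dimethoxycyclohexa-2,5-diene-1,4-dione | CCCCCCCCCCCCCCCCCCCCC1=C(OC)C(=O)C=C(OC)C1=O
F4 | step 6 | docos-1-yne | CCCCCCCCCCCCCCCCCCCCC#C
F5 | step 6 | lithium docos-1-yn-1-ide | CCCCCCCCCCCCCCCCCCCCC#C[Li]
F6 | step 6 | tricos-2-ynal | CCCCCCCCCCCCCCCCCCCCC#CC=O
F7 | step 6 | 1-(tert-butyldimethylsilyloxy)-3-icosyl-5-methoxy-7-oxabicyclo[2.2.1]hepta-2,5-diene-2-carbaldehyde (racemic) | O=CC1=C(CCCCCCCCCCCCCCCCCCCC)C2OC1(O[Si](C)(C)C(C)(C)C)C=C2OC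
F8 | step 6 | 6-[(tert-butyldimethylsilyl)oxy]-3-hydroxy-2-icosyl-4-methoxybenzaldehyde | CCCCCCCCCCCCCCCCCCCCc1c(O)c(OC)cc(O[Si](C)(C)C(C)(C)C)c1C=O
F9 | step 6 | 4-[(tert-butyldimethylsilyl)oxy]-3-formyl-2-icosyl-6-methoxyphenyl acetate | CCCCCCCCCCCCCCCCCCCCc1c(OC(C)=O)c(OC)cc(O[Si](C)(C)C(C)(C)C)c1C=O
F10 | step 6 | 3-acetoxy-6-[(tert-butyldimethylsilyl)oxy]-2-icosyl-4-methoxyphenyl formate | CCCCCCCCCCCCCCCCCCCCc1c(OC(C)=O)c(OC)cc(O[Si](C)(C)C(C)(C)C)c1OC=O
F11 | step 7 | 4-hydroxy-2-icosyl-6-methoxy-1,3-phenylene diacetate | CCCCCCCCCCCCCCCCCCCCc1c(OC(C)=O)c(OC)cc(O)c1OC(C)=O
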